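3 questions, and you want a quick number for each before larch is charged, so here is the quantity I would put the order and the yield on.

| flask | starting material | reagent | free catalyst | product | time |
|---|---|---|---|---|---|
| elm | 0.500 M | 1.25 M | 0.0400 M |  |  |
| cedar | 0.300 M | 1.05 M | 0.0400 M |  |  |
| ash | 0.500 M | 1.25 M | 0.0600 M |  |  |
| birch | 0.500 M | 1.25 M | 0.0400 M | 0.150 M |  |
| larch | 0.250 M | 2.50 M | 0.0400 M |  | 17 min |

- elm run (time / min: [product] / M): 2.4: 0.0659; 4.9: 0.1532; 7.3: 0.2223; 9.7: 0.2723; 12: 0.3110; 15: 0.3504; 17: 0.3666
- cedar run (time / min: [product] / M): 2.4: 0.0397; 4.9: 0.1033; 7.3: 0.1450; 9.7: 0.1736; 12: 0.1955; 15: 0.2158; 17: 0.2338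
- ash run (time / min: [product] / M): 2.4: 0.0903; 4.9: 0.2136; 7.3: 0.2846; 9.7: 0.3402; 12: 0.3743; 15: 0.4055; 17: 0.4178
- birch run (time / min: [product] / M): 2.4: 0.2142; 4.9: 0.3065; 7.3: 0.3708; 9.7: 0.4249; 12: 0.4656; 15: 0.4981; 17: 0.5200

(readings scatter by 0.002 M)

- Overall: starting material + reagent -> product, with free catalyst as catalyst.
- Constant volume, constant temperature.
- The analysis sees a species whether free or bound.
- An order is taken over about fifteen percent of the charge, up and down.

- the power of [free catalyst] that the first rate follows, about the charge of the elm run; measure it at two percent of starting material made into product
- the cedar run starts with 0.200 M less of starting material and of reagent than the elm run, and with no product. Compared where both hold the same amount of starting material, once fifteen percent of what the cedar run was charged with has turned into product, is the cedar run faster, slower or alike (within a tenth)?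
- product in the larch run at 17 min, as a share of the starting material charged

I use the log clock of a run: the natural log of one over the fraction of the charged starting material still unconverted. Integrating a rate first order in starting material gives exactly this, and a pseudo-first-order flask runs it linearly in time. Elm has converted 73.3 % at 17 min, so its log clock stands at 1.32. Ash has converted 83.6 % at that time, a clock of 1.81, on 1.50 times elm's catalyst. The ratio of clocks 1.37 is less than the catalyst ratio, and it gives an exponent of 0.770. That is my rough order in catalyst, taken over the whole run and not at two percent.

For cedar against elm I compare slopes where both flasks hold the same starting material, not clocks at one time. Around the point asked, cedar's slope from 2.4 min to 4.9 min reads 0.0254 M min⁻¹, and elm's from 7.3 min to 9.7 min, where elm holds that same amount, reads 0.0208 M min⁻¹. Cedar's slope is higher than elm's by a read ratio of 1.22, so I say faster. No run varies reagent apart from starting material, so for larch I borrow the catalyst exponent for reagent. Elm's clock then becomes 2.25, which is 89.5 % of the charge at 17 min.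

The forecast you sent says 0.85, faster and 93 %, reading cedar as “mild substrate saturation and/or catalyst loss”. We agree on the direction; its order and its yield both stand above mine.

The simulation gives 0.59, faster and 77.0 %.

    active catalyst + starting material → catalyst-substrate complex (5.490 M⁻¹ min⁻¹)
    catalyst-substrate complex + reagent → loaded catalyst (3.264 M⁻¹ min⁻¹)
    loaded catalyst → product + active catalyst (4.764 min⁻¹)
    free catalyst + reagent → active catalyst + reagent (1.098 M⁻¹ min⁻¹)
    2 active catalyst → 2 spent catalyst (3.120 M⁻¹ min⁻¹)

Ash's clock ratio applied to elm's quarter time of 4.02 min gives 2.93 min, and ash reached a quarter at 3.02 min. Larch's clock reads 1.47 at 17 min, which is 1.11 times elm's, whereas the forecast's number is elm's clock scaled as if first order in everything but starting material. The reason is the loss of active catalyst in pairs to spent catalyst, a bimolecular termination. The larch run without that step gives 95.6 %, a clock of 3.12, and the step accounts for 81 % of what is missing.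

(Readings and results stem from a simulated flask with constants of no real substance, and the scatter is random.)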